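Every position of the benzene ring is numbered as in the target chromanone (C4a, C5, C6, C7, C8, C8a) when the target is discussed, and as in the 3,4-dihydrocoumarin (O1, C2 … C8a) for the lactone intermediates 10–17.

## Analysis of the target

The target is a 2,3-dimethylchroman-4-one whose benzene ring carries no hydrogen: C4a holds the ketone, C5 a hydroxyl, C6 the C3 carbon of an octanoic acid, C7 a methoxy group, C8 a prenyl group and C8a the ring oxygen. There are three stereocentres. C2 (S) and C3 (R) are neighbours in the pyranone and carry their methyl groups cis; the benzylic carbon of the side chain (R) lies across the arene, so neither set can steer the other and each needs its own source of asymmetry. The cis pyranone is the fragile part: C3 is alpha to the ketone and epimerises through the enol to the more stable trans isomer, and the O1–C2 bond can open by retro-oxa-Michael reaction under base. The prenyl group does not tolerate strong acid, and the free acid can close onto the C5 hydroxyl. The difficulties are the placing of six different substituents, the fact that two oxygens (O5 and O8a) flank C4a while only O8a may close the pyranone, and a benzylic stereocentre whose two alkyl arms (CH2CO2H and n-pentyl) differ little. The strategy rests on the chain O5–C5–C6–C(benzylic)–CH2–CO2H: closed, these atoms are a 4-pentyl-3,4-dihydrocoumarin, which hides O5 and the acid in one ring and can be assembled by adding a two-carbon acetate unit across an o-quinone methide of the benzene ring.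

## Retrosynthetic reasoning

**20 to 18.** The carboxyl group and O5 of target 20 are joined to give the tricyclic aryl lactone 18, so that the only bond broken in the last forward step is the O5–acyl bond, by lithium hydroxide 19. Nothing is built at the end. The forward reaction only has to open an aryl ester faster than base removes the proton at C3 of the pyranone.

**18 to 17.** The O–C bond of the pyranone (O7–C8 in 18, O1–C2 of the target) is cut, which leads to the hydroxy enone 17. This bond can be closed by a catalytic chiral base, with the second centre following by protonation, and in 17 there is only one free phenol because the lactone holds the other oxygen. The forward step must select one face of the enone beta-carbon and protonate the ring enolate kinetically to the cis isomer.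

**17 to 15 and 16, then 15 to 13 and 14.** The aryl–prenyl bond is cut to bromide 15 and stannane 16, and the C–Br bond to phenol 13 and N-bromosuccinimide 14. The prenyl group enters after the Lewis-acid step because it is acid sensitive, and before ring closure so that the cis pyranone never meets hot palladium. In 13 the carbon to be brominated is the last ring C–H, so no choice of position arises.

**13 to 11 and 12.** The aryl–acyl bond (C4a–C4 of the target) is cut to phenol 11 and tigloyl chloride 12, which brings C2, C3, C4 and both methyl groups in one piece. The forward acylation has to choose C8 of 11 over C6.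

**11 to 10.** The free hydroxyl of 11 is masked as the benzyl ether 10. This oxygen must be blocked in all earlier steps, so that only one phenol can give a quinone methide and only one can end up in the lactone.

**10 to 9 and 8, with 9 from 7.** This is the key disconnection. The benzylic C–CH2 bond and the O–acyl bond of lactone 10 are cut, which gives the o-quinone methide 9 and the acetate donor 8. The cut is made here because the aryl group then acts as a planar electrophile; the alternative, adding a 2,6-dioxygenated aryl nucleophile to an oct-2-enoate, is sterically poor. The same event creates the stereocentre, attaches both side-chain carbons and ties up O5. Methide 9 cannot be stored and is released from the racemic sulfone 7 by base.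

**7 to 5 and 6, 5 to 3 and 4, 3 to 1 and 2.** The C–S bond of 7 leads to benzylic alcohol 5 and sulfinic acid 6, the pentyl–carbinol bond of 5 to aldehyde 3 and Grignard reagent 4, and the benzyl ether of 3 to aldehyde 1 and benzyl bromide 2. These three steps are routine, so the risk of the route sits in the annulation.

## Alternatives that were turned down

**Alternative 1:** The C2–C3 bond of the pyranone is cut. The methyl ester A1, which already holds the side chain, the prenyl group and both methoxy groups, is traced back to the alpha-diazo ethyl ketone A2, in which C8a carries an ethoxy group. In the forward step a chiral dirhodium tetracarboxylate turns the diazo carbon into a carbenoid at C3 that inserts into a C–H bond of the OCH2 group and closes the six-membered ring.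
- For: C2 and C3 arise together in one irreversible C–C bond formation under catalyst control, which is a sounder way to fix a cis pair than a reversible oxa-Michael addition with kinetic protonation. The prenyl group is already in place, so no late coupling is needed. On these two points the alternative is stronger.
- Against: the carbenoid carbon bears a methyl group and can be lost by 1,2-hydride shift to the vinyl ketone. The ether oxygen lies in a five-ring relationship to the carbenoid and can form an oxonium ylide. The C5 methoxy group on the other flank offers a second, unwanted six-ring insertion. A1 still needs selective cleavage of the C5 methyl ether and saponification of a methyl ester beside the epimerisable cis ring. The benzylic centre of A2 must be bought earlier by a separate asymmetric step on a crowded arene.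
- Comparison: the chosen route gives up the one-step formation of C2 and C3. In return one annulation delivers the benzylic centre, the two side-chain carbons and the masking of O5, on a precursor three steps from a simple aldehyde, and its last ester is an aryl lactone that opens far more easily than a methyl ester.

**Alternative 2:** The benzylic stereocentre is made by breaking the symmetry of the prochiral cyclobutanone A4. A peroxide oxidant under chiral Brønsted acid catalysis inserts oxygen into one of the two enantiotopic CO–CH2 bonds (Baeyer–Villiger reaction) and gives the gamma-lactone A3.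
- For: A4 is easy to reach and no reactive intermediate of uncertain alkene geometry is involved. The 2,6-dimethoxy-4-benzyloxy ring of A3 is locally symmetric, so the later acylation beside O8a cannot go to a wrong position, and O5 is then freed by chelation-controlled cleavage of the methyl ether next to the ketone. On arene regiochemistry this alternative is stronger than the chosen route, which relies on an innate C8 preference in step 6.
- Against: the key step forms a C–O bond and no skeletal C–C bond, so the CH2–O arm of A3 must be rebuilt into the pentyl chain (ring opening, activation of the primary alcohol, four-carbon extension). The oxidant meets a very electron-rich arene. The two ortho methoxy groups twist the aryl ring and weaken the distinction between the enantiotopic bonds. The sequence would be clearly longer.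
- Comparison: the chosen strategy gives the pentyl chain and the acetic acid arm at the right oxidation level straight from the key step, with O5 masked in the same ring.

**Alternative 3:** The benzene ring itself is disconnected. Heating the 4-substituted 3-ethoxycyclobutenone A6 opens it to a vinylketene that adds the siloxyalkyne A7; ring opening of the new cyclobutenone and six-electron electrocyclisation give the pentasubstituted phenol A5 (Danheiser benzannulation).
- For: every ring substituent, the prenyl group included, is placed by the connectivity of the two partners, with no electrophilic substitution, halogenation or cross-coupling. In regiocontrol over the arene this is the strongest of the four plans.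
- Against: the annulation creates no stereocentre, so the benzylic centre must already be present in A6 beside an enolisable four-membered ketone, with no evident catalytic way to install it. A5 then needs O-methylation, desilylation, acylation at the last ring C–H and ring closure, and finally cleavage of an ethyl ether and a methyl ester in the presence of the prenyl group and the cis pyranone. O5 is an ether that needs a Lewis acid at the end.
- Comparison: the chosen strategy accepts two electrophilic substitutions and one cross-coupling on the arene in exchange for a catalytic, early and short entry to the benzylic stereocentre, and O5 is released by cold hydroxide.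

Key step: step 4

Assumption: the (5aR,10bS) triazolium salt in step 4 is taken to direct attack to the Si face of the methide carbon, and quinidine in step 9 is taken to give the (8S,9R) ring because quinine gives the mirror-image cis ring with 7-hydroxy-8-tigloylcoumarins; the catalyst meant in each step is the enantiomer or pseudoenantiomer that gives 10 and 18 as drawn.

## Route

**Step 1**
Reactants: 1 2,4-dihydroxy-6-methoxybenzaldehyde; 2 benzyl bromide
Product: 3 4-(benzyloxy)-2-hydroxy-6-methoxybenzaldehyde
Conditions: BnBr (1.05 equiv), K2CO3 (1.1 equiv), acetone, rt
Reagents that add atoms: benzyl bromide, BrCc1ccccc1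
Why: Williamson ether synthesis; the 2-hydroxyl is held in a hydrogen bond to the formyl oxygen and is the weaker nucleophile, so one equivalent of 2 should react at the 4-hydroxyl.

**Step 2**
Reactants: 3 4-(benzyloxy)-2-hydroxy-6-methoxybenzaldehyde; 4 pentylmagnesium bromide
Product: 5 1-[4-(benzyloxy)-2-hydroxy-6-methoxyphenyl]hexan-1-ol (racemic)
Conditions: n-C5H11MgBr (2.5 equiv), THF, 0 °C to rt; aq. NH4Cl
Reagents that add atoms: pentylmagnesium bromide, CCCCC[Mg]Br
Why: Grignard addition; the first equivalent forms the magnesium phenoxide and the second adds to the chelated aldehyde, and the new carbinol centre may be racemic because it is erased in step 4.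

**Step 3**
Reactants: 5 1-[4-(benzyloxy)-2-hydroxy-6-methoxyphenyl]hexan-1-ol; 6 4-methylbenzenesulfinic acid
Product: 7 5-(benzyloxy)-3-methoxy-2-[1-(4-methylbenzenesulfonyl)hexyl]phenol (racemic)
Conditions: p-TolSO2H (1.5 equiv), CH2Cl2, 0 °C to rt
Reagents that add atoms: 4-methylbenzenesulfinic acid, Cc1ccc(cc1)S(=O)O
Why: Acid-promoted SN1-type substitution; the oxygen-stabilised benzylic cation is trapped by sulfinate through sulfur to give the sulfone, which is the thermodynamic and usually crystalline product.

**Step 4**
Reactants: 7 5-(benzyloxy)-3-methoxy-2-[1-(4-methylbenzenesulfonyl)hexyl]phenol; 8 4-nitrophenyl acetate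
Product: 10 (4R)-7-(benzyloxy)-5-methoxy-4-pentyl-3,4-dihydro-2H-chromen-2-one, via o-quinone methide 9 (not isolated)
Conditions: (5aR,10bS)-2-mesityl-5a,10b-dihydro-4H,6H-indeno[2,1-b][1,2,4]triazolo[4,3-d][1,4]oxazin-2-ium tetrafluoroborate (20 mol %), Cs2CO3 (2.5 equiv), 8 (2.5 equiv), 4 Å MS, THF, rt
Reagents that add atoms: 4-nitrophenyl acetate, CC(=O)Oc1ccc(cc1)[N+](=O)[O-]
Why: Cs2CO3 deprotonates the phenol of 7 and the phenoxide expels p-toluenesulfinate by 1,4-elimination to give 9, so the stereocentre of racemic 7 is erased before any chiral information is needed. The carbene freed from the triazolium salt attacks 8, 4-nitrophenoxide leaves, and the acetyl azolium is deprotonated to an azolium enolate. The enolate carbon adds to the exocyclic carbon of 9 (C4–C3 bond), the ring re-aromatises, and the phenoxide then attacks the acyl azolium in a 6-exo-trig acyl substitution that closes the lactone (O1–C2 bond) and returns the carbene. The closest known reaction type is the carbene-catalysed formal [4+2] annulation of o-quinone methides released from 2-(1-sulfonylalkyl)phenols with azolium enolates of activated esters, which gives 3,4-dihydrocoumarins; an alkyl-substituted methide with the unsubstituted acetate enolate is the least explored pairing within it. C4 is set in the C–C bond-forming event by the catalyst alone: the indane-fused backbone closes one face of the enolate, and with the methide oxygen held near the azolium the Si face of the methide carbon is expected to be attacked, which gives 4R. The step needs enantioface selection on a planar methide and capture of 9 before it tautomerises to the 2-(hex-1-enyl)phenol; the alkoxy groups ortho and para to the methide carbon lower its electrophilicity and lengthen its lifetime, the single free hydroxyl allows only one methide, and reversible re-addition of sulfinate lets the E and Z forms of 9 equilibrate so that the faster-reacting E form is drained.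

**Step 5**
Reactants: 10 (4R)-7-(benzyloxy)-5-methoxy-4-pentyl-3,4-dihydro-2H-chromen-2-one
Product: 11 (4R)-7-hydroxy-5-methoxy-4-pentyl-3,4-dihydro-2H-chromen-2-one
Conditions: H2 (1 atm), 10% Pd/C, EtOAc, rt
Reagents that add atoms: none
Why: Hydrogenolysis of a benzyl aryl ether; C4 has only C–C and C–H bonds and is not touched, and ethyl acetate is used so that no alcohol can open the aryl lactone.

**Step 6**
Reactants: 11 (4R)-7-hydroxy-5-methoxy-4-pentyl-3,4-dihydro-2H-chromen-2-one; 12 (2E)-2-methylbut-2-enoyl chloride (tigloyl chloride)
Product: 13 (4R)-7-hydroxy-5-methoxy-8-[(2E)-2-methylbut-2-enoyl]-4-pentyl-3,4-dihydro-2H-chromen-2-one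
Conditions: 12 (1.3 equiv), AlCl3 (3 equiv), CH2Cl2–PhNO2, 0 °C to rt; cold dil. HCl
Reagents that add atoms: (2E)-2-methylbut-2-enoyl chloride, C/C=C(\C)C(Cl)=O
Why: Friedel–Crafts acylation ortho to the hydroxyl; C8 is para to the methoxy group and flanked only by the hydroxyl and the ring-held lactone oxygen, whereas C6 lies between the hydroxyl and a methoxy group whose methyl is turned toward it by the C4 substituent. The same C8 preference is the rule for 5,7-dioxygenated coumarins, whose benzene ring carries the same donors in the same places.

**Step 7**
Reactants: 13 (4R)-7-hydroxy-5-methoxy-8-[(2E)-2-methylbut-2-enoyl]-4-pentyl-3,4-dihydro-2H-chromen-2-one; 14 N-bromosuccinimide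
Product: 15 (4R)-6-bromo-7-hydroxy-5-methoxy-8-[(2E)-2-methylbut-2-enoyl]-4-pentyl-3,4-dihydro-2H-chromen-2-one
Conditions: NBS (1.05 equiv), CH2Cl2, −20 to 0 °C, dark
Reagents that add atoms: N-bromosuccinimide, O=C1CCC(=O)N1Br
Why: Electrophilic aromatic bromination; C6 is the only ring C–H and is ortho to the free hydroxyl, while the electron-poor enone alkene does not compete under ionic conditions.

**Step 8**
Reactants: 15 (4R)-6-bromo-7-hydroxy-5-methoxy-8-[(2E)-2-methylbut-2-enoyl]-4-pentyl-3,4-dihydro-2H-chromen-2-one; 16 tributyl(3-methylbut-2-en-1-yl)stannane
Product: 17 (4R)-7-hydroxy-5-methoxy-6-(3-methylbut-2-en-1-yl)-8-[(2E)-2-methylbut-2-enoyl]-4-pentyl-3,4-dihydro-2H-chromen-2-one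
Conditions: 16 (1.5 equiv), Pd(P(t-Bu)3)2 (5 mol %), PhMe, 80 °C, degassed
Reagents that add atoms: tributyl(3-methylbut-2-en-1-yl)stannane, CCCC[Sn](CCCC)(CCCC)CC=C(C)C
Why: Stille coupling; the bulky electron-rich phosphine complex inserts into the hindered C–Br bond and reductive elimination at the unsubstituted allyl terminus gives the linear prenyl group. No base or fluoride is present, so the chelated phenol is not deprotonated and should not close onto the enone.

**Step 9**
Reactants: 17 (4R)-7-hydroxy-5-methoxy-6-(3-methylbut-2-en-1-yl)-8-[(2E)-2-methylbut-2-enoyl]-4-pentyl-3,4-dihydro-2H-chromen-2-one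
Product: 18 (4R,8S,9R)-5-methoxy-8,9-dimethyl-6-(3-methylbut-2-en-1-yl)-4-pentyl-3,4,8,9-tetrahydro-2H,10H-pyrano[2,3-f]chromene-2,10-dione
Conditions: quinidine (20 mol %), PhCl, 15 °C; cold filtration through silica
Reagents that add atoms: none
Why: Cinchona-base-catalysed intramolecular oxa-Michael addition (6-endo-trig), known for 7-hydroxy-8-tigloylcoumarins, of which 17 is the 3,4-dihydro analogue; the quinuclidine nitrogen deprotonates the phenol and holds the phenoxide as a chiral ion pair that closes on one face of the beta-carbon and sets C8 (C2 of the target) as S. The ammonium ion then protonates the ring enolate on the face away from the new C8 methyl group, which sets C9 (C3 of the target) as R and gives the kinetic cis ring; C4 is too remote to interfere, and the lactone leaves no second oxygen that could close instead.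

**Step 10**
Reactants: 18 (4R,8S,9R)-5-methoxy-8,9-dimethyl-6-(3-methylbut-2-en-1-yl)-4-pentyl-3,4,8,9-tetrahydro-2H,10H-pyrano[2,3-f]chromene-2,10-dione; 19 lithium hydroxide
Product: 20 (3R)-3-[(2S,3R)-5-hydroxy-7-methoxy-2,3-dimethyl-8-(3-methylbut-2-en-1-yl)-4-oxo-3,4-dihydro-2H-chromen-6-yl]octanoic acid
Conditions: LiOH (2.2 equiv), THF–H2O (3:1), 0 °C, short reaction time; cold 0.5 M HCl to pH 3–4
Reagents that add atoms: lithium hydroxide, [Li+].[OH-]
Why: Saponification of an aryl ester, whose phenoxide leaving group makes attack at the lactone carbonyl much faster than removal of the C3 proton of the pyranone. Once the ring is open the C5 phenoxide is conjugated with the C4 carbonyl, which lowers the acidity of C3–H further and protects the cis ring; mild cold acidification avoids re-closure of the lactone.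

## Compound list

1 | 2,4-dihydroxy-6-methoxybenzaldehyde | O=Cc1c(O)cc(O)cc1OC | starting material
2 | benzyl bromide | BrCc1ccccc1 | starting material
3 | 4-(benzyloxy)-2-hydroxy-6-methoxybenzaldehyde | O=Cc1c(O)cc(OCc2ccccc2)cc1OC | intermediate
4 | pentylmagnesium bromide | CCCCC[Mg]Br | starting material
5 | 1-[4-(benzyloxy)-2-hydroxy-6-methoxyphenyl]hexan-1-ol (racemic) | CCCCCC(O)c1c(O)cc(OCc2ccccc2)cc1OC | intermediate
6 | 4-methylbenzenesulfinic acid | Cc1ccc(cc1)S(=O)O | starting material
7 | 5-(benzyloxy)-3-methoxy-2-[1-(4-methylbenzenesulfonyl)hexyl]phenol (racemic) | CCCCCC(c1c(O)cc(OCc2ccccc2)cc1OC)S(=O)(=O)c1ccc(C)cc1 | intermediate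
8 | 4-nitrophenyl acetate | CC(=O)Oc1ccc(cc1)[N+](=O)[O-] | starting material
9 | (6E)-3-(benzyloxy)-6-hexylidene-5-methoxycyclohexa-2,4-dien-1-one (o-quinone methide, not isolated) | CCCCC/C=C1/C(=O)C=C(OCc2ccccc2)C=C1OC | intermediate
10 | (4R)-7-(benzyloxy)-5-methoxy-4-pentyl-3,4-dihydro-2H-chromen-2-one | CCCCC[C@@H]1CC(=O)Oc2cc(OCc3ccccc3)cc(OC)c21 | intermediate
11 | (4R)-7-hydroxy-5-methoxy-4-pentyl-3,4-dihydro-2H-chromen-2-one | CCCCC[C@@H]1CC(=O)Oc2cc(O)cc(OC)c21 | intermediate
12 | (2E)-2-methylbut-2-enoyl chloride (tigloyl chloride) | C/C=C(\C)C(Cl)=O | starting material
13 | (4R)-7-hydroxy-5-methoxy-8-[(2E)-2-methylbut-2-enoyl]-4-pentyl-3,4-dihydro-2H-chromen-2-one | CCCCC[C@@H]1CC(=O)Oc2c(C(=O)/C(C)=C/C)c(O)cc(OC)c21 | intermediate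
14 | N-bromosuccinimide | O=C1CCC(=O)N1Br | starting material
15 | (4R)-6-bromo-7-hydroxy-5-methoxy-8-[(2E)-2-methylbut-2-enoyl]-4-pentyl-3,4-dihydro-2H-chromen-2-one | CCCCC[C@@H]1CC(=O)Oc2c(C(=O)/C(C)=C/C)c(O)c(Br)c(OC)c21 | intermediate
16 | tributyl(3-methylbut-2-en-1-yl)stannane | CCCC[Sn](CCCC)(CCCC)CC=C(C)C | starting material
17 | (4R)-7-hydroxy-5-methoxy-6-(3-methylbut-2-en-1-yl)-8-[(2E)-2-methylbut-2-enoyl]-4-pentyl-3,4-dihydro-2H-chromen-2-one | CCCCC[C@@H]1CC(=O)Oc2c(C(=O)/C(C)=C/C)c(O)c(CC=C(C)C)c(OC)c21 | intermediate
18 | (4R,8S,9R)-5-methoxy-8,9-dimethyl-6-(3-methylbut-2-en-1-yl)-4-pentyl-3,4,8,9-tetrahydro-2H,10H-pyrano[2,3-f]chromene-2,10-dione | CCCCC[C@@H]1CC(=O)Oc2c1c(OC)c(CC=C(C)C)c3O[C@@H](C)[C@@H](C)C(=O)c23 | intermediate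
19 | lithium hydroxide | [Li+].[OH-] | starting material
20 | (3R)-3-[(2S,3R)-5-hydroxy-7-methoxy-2,3-dimethyl-8-(3-methylbut-2-en-1-yl)-4-oxo-3,4-dihydro-2H-chromen-6-yl]octanoic acid | CCCCC[C@H](CC(=O)O)c1c(O)c2c(c(CC=C(C)C)c1OC)O[C@@H](C)[C@@H](C)C2=O | target

## Step count and least certain steps

Total: 10 steps. Longest linear sequence: 10 steps, from aldehyde 1 (the route is fully linear).

**Step 4 (key step).** The alkyl-substituted methide may tautomerise to the styrene or dimerise faster than the small stationary amount of acetate enolate captures it. Facial selectivity may be poor, because the enolate has no alpha-substituent and the methide carbon is flanked by a carbonyl and a methoxy-bearing carbon, so its E/Z preference is small. The phenoxide of 7 may also be O-acetylated and stall.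
Fallback: the fallback sets out from aldehyde 3. A Wittig reaction with (ethoxycarbonylmethylene)triphenylphosphorane in hot N,N-diethylaniline gives ethyl 3-[4-(benzyloxy)-2-hydroxy-6-methoxyphenyl]prop-2-enoate F1, which lactonises in the same pot to 7-(benzyloxy)-5-methoxy-2H-chromen-2-one F2. Copper-catalysed asymmetric conjugate addition of Grignard reagent 4 (CuBr·SMe2, a Josiphos-type ferrocenyl bisphosphine, CH2Cl2, −72 °C, cold quench) then delivers the pentyl group to C4 and returns to the route at lactone 10.

**Step 6.** The acyl group may enter at C6 instead of C8, and the Lewis acid may close the hydroxy enone prematurely to a stereorandom chromanone.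
Fallback: the fallback sets out from phenol 11 and reverses the order of the two electrophilic substitutions, so that the same innate preference is used the other way round. Bromination with 14 gives (4R)-6-bromo-7-hydroxy-5-methoxy-4-pentyl-3,4-dihydro-2H-chromen-2-one F3; Friedel–Crafts acylation of this compound with 12 can then only take place at C8 and returns to the route at bromide 15.

**Step 8.** Oxidative addition into the di-ortho-substituted, electron-rich C–Br bond may be slow, so that protodebromination, thermal closure of the hydroxy enone or transfer of the branched 1,1-dimethylallyl group competes.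
Fallback: the fallback sets out from phenol 13 and needs no halide. Palladium-catalysed O-allylation with tert-butyl 2-methylbut-3-en-2-yl carbonate (Pd(PPh3)4, THF, rt) gives (4R)-5-methoxy-7-[(2-methylbut-3-en-2-yl)oxy]-8-[(2E)-2-methylbut-2-enoyl]-4-pentyl-3,4-dihydro-2H-chromen-2-one F4. An aromatic Claisen rearrangement in toluene at about 100 °C moves the allyl unit with inversion to C6, the only free ortho carbon, as a linear prenyl group and returns to the route at 17.

**Step 9.** Face selection at the beta-carbon may be insufficient, and the cis ring may drift to the trans isomer by epimerisation at C9 if the base stays in contact too long.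
Fallback: the fallback sets out from 17 and replaces catalyst control by separation. Because C4 is already R, the two cis rings are diastereomers; closure with an achiral tertiary amine (DABCO, PhCl, 0 °C) under kinetic control gives 18 together with (4R,8R,9S)-5-methoxy-8,9-dimethyl-6-(3-methylbut-2-en-1-yl)-4-pentyl-3,4,8,9-tetrahydro-2H,10H-pyrano[2,3-f]chromene-2,10-dione F5. These are separated by chromatography or crystallisation, at the cost of up to half the material, and the route continues from 18.

**Step 10.** Hydroxide may remove the C9 proton (C3 of the target) before the lactone has opened, with epimerisation to the trans ring or retro-oxa-Michael opening, and the acid may re-close onto O5 on acidification.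
Fallback: the fallback sets out from 18 and avoids free hydroxide. Neutral transesterification with allyl alcohol, catalysed by (ClBu2Sn)2O in toluene at 80 °C, gives prop-2-en-1-yl (3R)-3-[(2S,3R)-5-hydroxy-7-methoxy-2,3-dimethyl-8-(3-methylbut-2-en-1-yl)-4-oxo-3,4-dihydro-2H-chromen-6-yl]octanoate F6. The allyl ester is then removed with Pd(PPh3)4 and sulfinic acid 6 as allyl acceptor at rt, which arrives at target 20.

## Further compounds

F1 | step 4 | ethyl 3-[4-(benzyloxy)-2-hydroxy-6-methoxyphenyl]prop-2-enoate (E/Z mixture, not isolated) | CCOC(=O)C=Cc1c(O)cc(OCc2ccccc2)cc1OC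
F2 | step 4 | 7-(benzyloxy)-5-methoxy-2H-chromen-2-one | O=C1C=Cc2c(OC)cc(OCc3ccccc3)cc2O1
F3 | step 6 | (4R)-6-bromo-7-hydroxy-5-methoxy-4-pentyl-3,4-dihydro-2H-chromen-2-one | CCCCC[C@@H]1CC(=O)Oc2cc(O)c(Br)c(OC)c21
F4 | step 8 | (4R)-5-methoxy-7-[(2-methylbut-3-en-2-yl)oxy]-8-[(2E)-2-methylbut-2-enoyl]-4-pentyl-3,4-dihydro-2H-chromen-2-one | CCCCC[C@@H]1CC(=O)Oc2c(C(=O)/C(C)=C/C)c(OC(C)(C)C=C)cc(OC)c21
F5 | step 9 | (4R,8R,9S)-5-methoxy-8,9-dimethyl-6-(3-methylbut-2-en-1-yl)-4-pentyl-3,4,8,9-tetrahydro-2H,10H-pyrano[2,3-f]chromene-2,10-dione | CCCCC[C@@H]1CC(=O)Oc2c1c(OC)c(CC=C(C)C)c3O[C@H](C)[C@H](C)C(=O)c23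
F6 | step 10 | prop-2-en-1-yl (3R)-3-[(2S,3R)-5-hydroxy-7-methoxy-2,3-dimethyl-8-(3-methylbut-2-en-1-yl)-4-oxo-3,4-dihydro-2H-chromen-6-yl]octanoate | CCCCC[C@H](CC(=O)OCC=C)c1c(O)c2c(c(CC=C(C)C)c1OC)O[C@@H](C)[C@@H](C)C2=O
A1 | alternative 1 | methyl (3R)-3-[(2S,3R)-5,7-dimethoxy-2,3-dimethyl-8-(3-methylbut-2-en-1-yl)-4-oxo-3,4-dihydro-2H-chromen-6-yl]octanoate | CCCCC[C@H](CC(=O)OC)c1c(OC)c2c(c(CC=C(C)C)c1OC)O[C@@H](C)[C@@H](C)C2=O
A2 | alternative 1 | methyl (3R)-3-[3-(2-diazopropanoyl)-4-ethoxy-2,6-dimethoxy-5-(3-methylbut-2-en-1-yl)phenyl]octanoate | CCCCC[C@H](CC(=O)OC)c1c(OC)c(C(=O)C(C)=[N+]=[N-])c(OCC)c(CC=C(C)C)c1OC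
A3 | alternative 2 | (4R)-4-[4-(benzyloxy)-2,6-dimethoxyphenyl]oxolan-2-one | O1C[C@H](CC1=O)c2c(OC)cc(OCc3ccccc3)cc2OC
A4 | alternative 2 | 3-[4-(benzyloxy)-2,6-dimethoxyphenyl]cyclobutan-1-one | O=C1CC(C1)c1c(OC)cc(OCc2ccccc2)cc1OC
A5 | alternative 3 | methyl (3R)-3-[6-ethoxy-2-hydroxy-3-(3-methylbut-2-en-1-yl)-4-(triisopropylsilyloxy)phenyl]octanoate | CCCCC[C@H](CC(=O)OC)c1c(O)c(CC=C(C)C)c(O[Si](C(C)C)(C(C)C)C(C)C)cc1OCC
A6 | alternative 3 | methyl (3R)-3-(2-ethoxy-4-oxocyclobut-2-en-1-yl)octanoate | CCCCC[C@H](CC(=O)OC)C1C(=O)C=C1OCC
A7 | alternative 3 | triisopropyl[(5-methylhex-4-en-1-yn-1-yl)oxy]silane | CC(C)=CCC#CO[Si](C(C)C)(C(C)C)C(C)C
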